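**Retrosynthetic overview**
1. Epoxytwinol A is a C2-symmetric head-to-head dimer. Cutting the two sp3–sp3 bonds of the central cycloocta-1,5-diene ring (the O–CH–CH–O bond and the CH–CH bond flanked by the two CHMe carbons) gives two identical 2H-pyrans.
2. Enabling feature: each oxygen ring (O, CHMe, CH, the cyclohexenone C=C, O–CH) is a latent 2H-pyran, the 6π-electrocyclised form of a 3-formyl-2-[(E)-propenyl]cyclohexenone. The bond from the enone α-carbon to the propenyl CH is therefore a vinyl–vinyl bond of the monomer and can come from cross-coupling of a β-bromo enal.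
3. Key operation: Stille coupling of the bromo enal with an (E)-propenylstannane, oxa-electrocyclisation and formal [4+4] dimerisation in one flask. The carbinol oxygen carries a di-tert-butylsilanol as a temporary hydrogen-bond template, removed in the last step.
4. The bromo enal comes from 2,5-dihydroxybenzaldehyde: bromination, quinone monoketal, tartrate-mediated asymmetric epoxidation, anti-selective ketone reduction, ketal hydrolysis, selective primary alcohol oxidation.
5. Ring order: carbocycle (from the arene), epoxide, both pyran rings, eight-membered ring.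

Key step: step 10

Assumption: the facial sense of the tartrate-mediated epoxidation in step 5 is set by the enantiomer of diisopropyl tartrate; whichever one delivers the (5R,6S)-epoxide 6 is taken.

**Route**

Step 1
Reactants: 1 2,5-dihydroxybenzaldehyde
Product: 2 2-bromo-3,6-dihydroxybenzaldehyde
Conditions: Br2 (1.05 equiv), CHCl3, 0 °C to 25 °C
Reagents that add atoms: bromine, BrBr
Why: Electrophilic aromatic bromination; the 5-hydroxyl, which is not tied up in the hydrogen bond to the formyl group, directs ortho, and the bromine should enter between it and the formyl group as in the bromination of isovanillin and other 3-hydroxybenzaldehydes.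

Step 2
Reactants: 2 2-bromo-3,6-dihydroxybenzaldehyde
Product: 3 2-bromo-6-hydroxy-3-methoxybenzaldehyde
Conditions: MeI (1.1 equiv), K2CO3 (1.0 equiv), DMF, 0 °C to 25 °C
Reagents that add atoms: iodomethane, CI
Why: Williamson etherification, selective for the 3-hydroxyl because the 6-hydroxyl is held in a six-membered hydrogen bond with the formyl oxygen and is much less nucleophilic.

Step 3
Reactants: 3 2-bromo-6-hydroxy-3-methoxybenzaldehyde
Product: 4 3-bromo-2-(hydroxymethyl)-4-methoxyphenol
Conditions: NaBH4, MeOH/THF, 0 °C
Reagents that add atoms: none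
Why: Borohydride reduction of the aryl aldehyde to the benzylic alcohol; nothing else in 3 is reducible under these conditions.

Step 4
Reactants: 4 3-bromo-2-(hydroxymethyl)-4-methoxyphenol
Product: 5 3-bromo-2-(hydroxymethyl)-4,4-dimethoxycyclohexa-2,5-dien-1-one
Conditions: PhI(OAc)2 (1.1 equiv), MeOH, 0 °C
Reagents that add atoms: methanol, CO
Why: Oxidative dearomatisation of a para-methoxyphenol (two-electron oxidation at the phenol, capture of the para position by methanol) gives the quinone monoketal with the ketal carbon next to the C–Br carbon and the free carbonyl next to the hydroxymethyl-bearing carbon.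

Step 5
Reactants: 5 3-bromo-2-(hydroxymethyl)-4,4-dimethoxycyclohexa-2,5-dien-1-one
Product: 6 (5R,6S)-3-bromo-5,6-epoxy-2-(hydroxymethyl)-4,4-dimethoxycyclohex-2-en-1-one
Conditions: Ph3COOH (1.5 equiv), NaN(SiMe3)2 (2 equiv), diisopropyl tartrate (1.2 equiv; enantiomer chosen for (5R,6S)-6), toluene, -78 °C to -40 °C
Reagents that add atoms: trityl hydroperoxide, OOC(c1ccccc1)(c1ccccc1)c1ccccc1
Why: Tartrate-mediated nucleophilic (Weitz–Scheffer-type) epoxidation: the sodium alkoxide of the hydroxymethyl group anchors the dienone to the chiral sodium tartrate/trityl peroxide aggregate, the peroxide adds on one enantiotopic face to the unsubstituted enone carbon next to the ketal and the enolate closes the cis-epoxide with loss of trityloxide, which sets both epoxide centres, while the bromine-bearing tetrasubstituted enone is too hindered to compete.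

Step 6
Reactants: 6 (5R,6S)-3-bromo-5,6-epoxy-2-(hydroxymethyl)-4,4-dimethoxycyclohex-2-en-1-one
Product: 7 (1S,5R,6R)-3-bromo-5,6-epoxy-2-(hydroxymethyl)-4,4-dimethoxycyclohex-2-en-1-ol (hydroxyl anti to the epoxide)
Conditions: iBu2AlH (2.5 equiv), THF, -78 °C; aq. KNaC4H4O6 work-up
Reagents that add atoms: none
Why: 1,2-Reduction of the α,β-epoxy ketone under chelation control: the aluminium reagent, bound as the primary alkoxide and to the epoxide oxygen, should deliver hydride on the epoxide face so that the new (1S)-hydroxyl stands anti to the epoxide, and the vinyl bromide, ketal and epoxide are inert at -78 °C.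

Step 7
Reactants: 7 (1S,5R,6R)-3-bromo-5,6-epoxy-2-(hydroxymethyl)-4,4-dimethoxycyclohex-2-en-1-ol
Product: 8 (4S,5R,6R)-2-bromo-5,6-epoxy-4-hydroxy-3-(hydroxymethyl)cyclohex-2-en-1-one
Conditions: 48% aq. HF, MeCN, 0 °C to 25 °C
Reagents that add atoms: water, O
Why: Acid-catalysed hydrolysis of the dimethyl ketal unveils the enone with bromine on the α-carbon and hydroxymethyl on the β-carbon; the epoxide, flanked by the carbonyl carbon and the carbinol, should resist opening and no stereocentre is touched.

Step 8
Reactants: 8 (4S,5R,6R)-2-bromo-5,6-epoxy-4-hydroxy-3-(hydroxymethyl)cyclohex-2-en-1-one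
Product: 9 (4S,5R,6R)-2-bromo-5,6-epoxy-3-formyl-4-hydroxycyclohex-2-en-1-one
Conditions: TEMPO (10 mol %), CuCl (10 mol %), O2 (1 atm), DMF, 25 °C
Reagents that add atoms: none
Why: Aerobic oxoammonium oxidation; the unhindered primary allylic alcohol should be oxidised much faster than the secondary carbinol flanked by the epoxide and the tetrasubstituted alkene, and the aldehyde does not over-oxidise without water.

Step 9
Reactants: 9 (4S,5R,6R)-2-bromo-5,6-epoxy-3-formyl-4-hydroxycyclohex-2-en-1-one
Product: 11 (4S,5S,6R)-2-bromo-4-{[di-tert-butyl(hydroxy)silyl]oxy}-5,6-epoxy-3-formylcyclohex-2-en-1-one, via silyl triflate 10 (not isolated)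
Conditions: tBu2Si(OTf)2 (1.2 equiv), 2,6-lutidine (3 equiv), CH2Cl2, -78 °C to 0 °C; then sat. aq. NaHCO3, THF, 0 °C
Reagents that add atoms: di-tert-butylsilyl bis(trifluoromethanesulfonate), CC(C)(C)[Si](OS(=O)(=O)C(F)(F)F)(OS(=O)(=O)C(F)(F)F)C(C)(C)C; water, O
Why: Silylation of the secondary alcohol by the highly electrophilic bis-triflate gives mono-alkoxysilyl triflate 10, which is too hindered to take up a second secondary alcohol and is hydrolysed by aqueous hydrogencarbonate to the silanol; di-tert-butylsilanols do not condense to disiloxanes, and the aldehyde (no α-hydrogen) and the epoxide should tolerate the lutidine-buffered conditions.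

Step 10
Reactants: 11 (4S,5S,6R)-2-bromo-4-{[di-tert-butyl(hydroxy)silyl]oxy}-5,6-epoxy-3-formylcyclohex-2-en-1-one (2 equiv) and 12 (E)-tributyl(prop-1-en-1-yl)stannane (2.2 equiv)
Product: 15 epoxytwinol A bis[di-tert-butyl(hydroxy)silyl] ether, via dienal 13 (not isolated), via 2H-pyran 14 (not isolated)
Conditions: Pd2(dba)3 (5 mol %), AsPh3 (20 mol %), toluene (0.5 M), 25 °C, then 40 °C in the same flask
Reagents that add atoms: none
Why: Zerovalent palladium inserts into the C–Br bond of the β-bromo enal 11 (a vinylogous acyl bromide), transmetalation with 12 and reductive elimination (Stille coupling, E geometry retained) join the enone α-carbon to the propenyl CH to give dienal 13, which closes by thermal disrotatory 6π-oxa-electrocyclisation to 2H-pyran 14, and two molecules of 14 then combine head to head in a formal [4+4] cycloaddition that forms the bond between the two O–CH carbons and the bond between the two ring CH carbons next to the CHMe groups. The closest known reaction types are the Stille coupling of α-halo enones with alkenylstannanes, the oxa-electrocyclisation/dimerisation cascade of 3-formyl-2-alkenyl epoxycyclohexenones set off by alcohol oxidation, and the hydrogen-bond-assisted [4+4] dimerisation of alkoxysilanol-bearing 2H-pyrans; here the cross-coupling only replaces the oxidation as the trigger. Each pyran ring closes by O–C bond formation in the electrocyclisation, and the cycloocta-1,5-diene ring closes intermolecularly, most likely stepwise because a concerted suprafacial thermal [4+4] is symmetry-forbidden: Michael-type union of the dienol ether terminus of one pyran with the enone β-carbon of the other, then collapse of the resulting dienolate/oxocarbenium pair at the two O–CH carbons. The six new stereocentres are controlled by the existing silyloxy and epoxide centres: the two C-methyl epimers of 14 interconvert through 13 (Curtin–Hammett situation) and the epimer with methyl on the epoxide face reacts, each pyran is attacked on the face opposite to its methyl group and epoxide (the silyloxy face), bonding across each diene is suprafacial, and head-to-head union of two identical homochiral units gives the C2-symmetric product. The step needs [4+4] over the competing Diels–Alder ([4+2]) dimerisations and head-to-head over head-to-tail orientation, which the two Si–OH groups should secure through a silanol–silanol hydrogen bond that, in the non-polar solvent, holds the two silyloxy faces together across the forming O–CH–CH–O bond.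

Step 11
Reactants: 15 epoxytwinol A bis[di-tert-butyl(hydroxy)silyl] ether
Product: 16 epoxytwinol A
Conditions: HF·pyridine, pyridine, THF, 0 °C to 25 °C
Reagents that add atoms: none
Why: Fluoride-driven cleavage of both Si–O–C bonds under buffered conditions that should leave the epoxy ketones and the bis-allylic ether bridges intact; no stereocentre is involved.

**Compound list**
1 | 2,5-dihydroxybenzaldehyde | O=Cc1cc(O)ccc1O | starting material
2 | 2-bromo-3,6-dihydroxybenzaldehyde | O=Cc1c(Br)c(O)ccc1O | intermediate
3 | 2-bromo-6-hydroxy-3-methoxybenzaldehyde | COc1ccc(O)c(C=O)c1Br | intermediate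
4 | 3-bromo-2-(hydroxymethyl)-4-methoxyphenol | COc1ccc(O)c(CO)c1Br | intermediate
5 | 3-bromo-2-(hydroxymethyl)-4,4-dimethoxycyclohexa-2,5-dien-1-one | OCC1=C(Br)C(OC)(OC)C=CC1=O | intermediate
6 | (5R,6S)-3-bromo-5,6-epoxy-2-(hydroxymethyl)-4,4-dimethoxycyclohex-2-en-1-one | OCC1=C(Br)C(OC)(OC)[C@@H]2O[C@@H]2C1=O | intermediate
7 | (1S,5R,6R)-3-bromo-5,6-epoxy-2-(hydroxymethyl)-4,4-dimethoxycyclohex-2-en-1-ol (hydroxyl anti to epoxide) | OCC1=C(Br)C(OC)(OC)[C@@H]2O[C@@H]2[C@H]1O | intermediate
8 | (4S,5R,6R)-2-bromo-5,6-epoxy-4-hydroxy-3-(hydroxymethyl)cyclohex-2-en-1-one | OCC1=C(Br)C(=O)[C@@H]2O[C@@H]2[C@H]1O | intermediate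
9 | (4S,5R,6R)-2-bromo-5,6-epoxy-3-formyl-4-hydroxycyclohex-2-en-1-one | O=CC1=C(Br)C(=O)[C@@H]2O[C@@H]2[C@H]1O | intermediate
10 | silyl triflate: (4S,5S,6R)-2-bromo-4-{[di-tert-butyl(trifluoromethanesulfonyloxy)silyl]oxy}-5,6-epoxy-3-formylcyclohex-2-en-1-one | O=CC1=C(Br)C(=O)[C@@H]2O[C@@H]2[C@H]1O[Si](OS(=O)(=O)C(F)(F)F)(C(C)(C)C)C(C)(C)C | intermediate
11 | (4S,5S,6R)-2-bromo-4-{[di-tert-butyl(hydroxy)silyl]oxy}-5,6-epoxy-3-formylcyclohex-2-en-1-one | O=CC1=C(Br)C(=O)[C@@H]2O[C@@H]2[C@H]1O[Si](O)(C(C)(C)C)C(C)(C)C | intermediate
12 | (E)-tributyl(prop-1-en-1-yl)stannane | C/C=C/[Sn](CCCC)(CCCC)CCCC | starting material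
13 | dienal: (4S,5S,6R)-4-{[di-tert-butyl(hydroxy)silyl]oxy}-5,6-epoxy-3-formyl-2-[(1E)-prop-1-en-1-yl]cyclohex-2-en-1-one | O=CC1=C(/C=C/C)C(=O)[C@@H]2O[C@@H]2[C@H]1O[Si](O)(C(C)(C)C)C(C)(C)C | intermediate
14 | 2H-pyran valence tautomer of 13 (3-methyl-3H-isochromen-5-one skeleton, (3R), methyl on the epoxide face, silyloxy on the opposite face) | C[C@H]1OC=C2C(=C1)C(=O)[C@@H]3O[C@@H]3[C@H]2O[Si](O)(C(C)(C)C)C(C)(C)C | intermediate
15 | epoxytwinol A bis[di-tert-butyl(hydroxy)silyl] ether (both secondary hydroxyls silylated) | C[C@H]1O[C@H]2C3=C(C(=O)[C@@H]4O[C@@H]4[C@H]3O[Si](O)(C(C)(C)C)C(C)(C)C)[C@@H]1[C@H]1C3=C([C@H](O[Si](O)(C(C)(C)C)C(C)(C)C)[C@H]4O[C@H]4C3=O)[C@@H]2O[C@@H]1C | intermediate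
16 | epoxytwinol A | C[C@H]1O[C@H]2C3=C(C(=O)[C@@H]4O[C@@H]4[C@H]3O)[C@@H]1[C@H]1C3=C([C@H](O)[C@H]4O[C@H]4C3=O)[C@@H]2O[C@@H]1C | target

**Step count**
Total: 11 steps. Longest linear sequence: 11 steps (1 to 16); 12 enters at step 10.

**Steps most likely to fail, with fallbacks**

Step 10. Process at risk: the tin bromide, arsine and palladium in the coupling medium may compete for the silanol hydrogen bonds, so that the pyran dimerises through the Diels–Alder ([4+2]) modes instead of head to head; slow oxidative addition would also leave the sensitive bromo enal to decompose. The fallback moves the cross-coupling ahead of the aldehyde and triggers the cascade by alcohol oxidation. It sets out from 8 and comes back at 15. Compound 8 is coupled with 12 at the alcohol oxidation level (Pd2(dba)3, AsPh3, toluene, 80 °C), where no pyran can form, to give the propenyl diol F1. The primary hydroxyl is silylated (tBuMe2SiCl, imidazole, CH2Cl2, 0 °C) to give the primary silyl ether F2. The secondary hydroxyl is converted as in step 9 into the silanol F3. The primary silyl ether is removed (pyridinium p-toluenesulfonate, MeOH, 0 °C) to give the primary alcohol F4. Oxidation of F4 (TEMPO, PhI(OAc)2, CH2Cl2) then releases dienal 13 in a tin- and palladium-free solution, which after exchange to toluene and concentration should electrocyclise to 14 and dimerise to 15.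

Step 6. Process at risk: hydride delivery through the non-chelated pathway, on the face opposite to the epoxide, which would place the hydroxyl syn to the epoxide. The fallback accepts that facial preference and corrects the centre by inversion. It sets out from 6 and comes back at 8. The primary hydroxyl of 6 is silylated (tBuMe2SiCl, imidazole, CH2Cl2) to give the silyl ether F5. Reduction with the non-chelating LiBHEt3 (THF, -78 °C), anti to the epoxide oxygen, gives the syn-epoxy alcohol F6. Mitsunobu inversion (4-nitrobenzoic acid, PPh3, diisopropyl azodicarboxylate, THF, 0 °C) gives the anti 4-nitrobenzoate F7. Mild methanolysis (K2CO3, MeOH, 0 °C) gives the anti alcohol F8. Treatment of F8 with 48% aq. HF in MeCN removes the silyl ether and the ketal together and gives 8.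

Step 5. Process at risk: insufficient discrimination of the two enantiotopic faces in the sodium tartrate aggregate, or addition–elimination of the peroxide at the bromine-bearing carbon. The fallback replaces hydroxyl-directed metal tartrate control by chiral ion-pair control on the protected substrate. It sets out from 5 and comes back at 6. The hydroxyl of 5 is protected (tBuPh2SiCl, imidazole, CH2Cl2) to give the silyl ether F9. Asymmetric phase-transfer epoxidation (tBuOOH, aq. NaOH, toluene, 0 °C, with N-benzylcinchonidinium chloride or its pseudoenantiomer N-benzylcinchoninium chloride, whichever delivers the required face) gives the epoxy ketone silyl ether F10. Desilylation of F10 (HF·pyridine, THF, 0 °C) gives 6.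

**Further compounds**
F1 | step 10 | (4S,5R,6R)-5,6-epoxy-4-hydroxy-3-(hydroxymethyl)-2-[(1E)-prop-1-en-1-yl]cyclohex-2-en-1-one | OCC1=C(/C=C/C)C(=O)[C@@H]2O[C@@H]2[C@H]1O
F2 | step 10 | primary tert-butyldimethylsilyl ether of F1 | CC(C)(C)[Si](C)(C)OCC1=C(/C=C/C)C(=O)[C@@H]2O[C@@H]2[C@H]1O
F3 | step 10 | di-tert-butyl(hydroxy)silyl ether (secondary oxygen) of F2 | CC(C)(C)[Si](C)(C)OCC1=C(/C=C/C)C(=O)[C@@H]2O[C@@H]2[C@H]1O[Si](O)(C(C)(C)C)C(C)(C)C
F4 | step 10 | primary alcohol: 4-{[di-tert-butyl(hydroxy)silyl]oxy}-5,6-epoxy-3-(hydroxymethyl)-2-[(1E)-prop-1-en-1-yl]cyclohex-2-en-1-one | OCC1=C(/C=C/C)C(=O)[C@@H]2O[C@@H]2[C@H]1O[Si](O)(C(C)(C)C)C(C)(C)C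
F5 | step 6 | tert-butyldimethylsilyl ether of 6 | CC(C)(C)[Si](C)(C)OCC1=C(Br)C(OC)(OC)[C@@H]2O[C@@H]2C1=O
F6 | step 6 | syn-epoxy alcohol (C-1 epimer of the silyl ether of 7, hydroxyl syn to epoxide) | CC(C)(C)[Si](C)(C)OCC1=C(Br)C(OC)(OC)[C@@H]2O[C@@H]2[C@@H]1O
F7 | step 6 | anti 4-nitrobenzoate (inverted at C-1) | CC(C)(C)[Si](C)(C)OCC1=C(Br)C(OC)(OC)[C@@H]2O[C@@H]2[C@H]1OC(=O)c1ccc(cc1)[N+](=O)[O-]
F8 | step 6 | primary tert-butyldimethylsilyl ether of 7 (hydroxyl anti to epoxide) | CC(C)(C)[Si](C)(C)OCC1=C(Br)C(OC)(OC)[C@@H]2O[C@@H]2[C@H]1O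
F9 | step 5 | tert-butyldiphenylsilyl ether of 5 | CC(C)(C)[Si](OCC1=C(Br)C(OC)(OC)C=CC1=O)(c1ccccc1)c1ccccc1
F10 | step 5 | tert-butyldiphenylsilyl ether of 6 | CC(C)(C)[Si](OCC1=C(Br)C(OC)(OC)[C@@H]2O[C@@H]2C1=O)(c1ccccc1)c1ccccc1
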